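**Strategy.** The cyclohex-2-enone ring is cut at C2=C3 and C5–C6. The ring ketone C1 makes the quaternary carbon C6 the α-carbon of an acetoacetate unit (C2–C1–C6), and C2=C3 is an aldol-condensation retron, so the partner is 2-methoxyacrolein (C3–C4–C5). C6 is carried as an allyl β-keto ester: the ester activates C6 for the Michael union at the hindered centre and stores the allyl group on oxygen. In one flask, Michael addition makes C5–C6, palladium-catalysed loss of CO2 moves the allyl group onto C6, and aldol condensation closes C2=C3. The precursor is an acyclic keto ester carrying only the methyl-bearing stereocentre, taken from (S)-2-chloropropanoyl chloride.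

Key step: step 4

Remark: ring atoms of the target are numbered C1 (C=O), C2=C3, C4 (OMe), C5 (CH2), C6 (quaternary). The keto ester made in step 3 is used as the mixture of epimers at its acidic ester α-carbon, a centre that step 4 erases.

**Step 1**
Reactants: 1 methoxyacetaldehyde
Product: 2 2-methoxyprop-2-enal (2-methoxyacrolein)
Conditions: aq. HCHO (37%), pyrrolidine (10 mol %), propionic acid (10 mol %), 2-propanol, 45 °C; distilled and used at once
Reagents that add atoms: formaldehyde, C=O
Why: Enamine formation, Mannich addition to formaldehyde and elimination of the amine (organocatalytic α-methylenation of an aldehyde) should give the 2-substituted acrolein, which has no stereocentre and is used fresh because it oligomerises.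

**Step 2**
Reactants: 3 1,2-dimethoxybenzene (veratrole), 4 (S)-2-chloropropanoyl chloride
Product: 5 (S)-2-chloro-1-(3,4-dimethoxyphenyl)propan-1-one
Conditions: AlCl3 (1.3 equiv), CH2Cl2, 0 °C
Reagents that add atoms: none
Why: Friedel–Crafts acylation of the activated arene should occur para to one methoxy group and meta to the other, and since the acylium carbon is not the stereocentre the (S) configuration is expected to be retained.

**Step 3**
Reactants: 5 (S)-2-chloro-1-(3,4-dimethoxyphenyl)propan-1-one, 6 prop-2-en-1-yl 3-oxobutanoate (allyl acetoacetate)
Product: 7 prop-2-en-1-yl (2RS,3S)-2-acetyl-4-(3,4-dimethoxyphenyl)-3-methyl-4-oxobutanoate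
Conditions: NaH (1.0 equiv), THF, 0 °C; then 5, THF–DMF, 0 → 23 °C; buffered (NH4Cl) work-up
Reagents that add atoms: none
Why: Acetoacetic ester alkylation: the soft sodium enolate of 6 displaces the activated secondary α-keto chloride by SN2 with inversion, which with the changed substituent ranking again reads (S), while the new ester α-carbon is acidic and stereochemically irrelevant.

**Step 4**
Reactants: 7 prop-2-en-1-yl (2RS,3S)-2-acetyl-4-(3,4-dimethoxyphenyl)-3-methyl-4-oxobutanoate, 2 2-methoxyprop-2-enal
Product: 10 (4R,6R)-6-[(2S)-1-(3,4-dimethoxyphenyl)-1-oxopropan-2-yl]-4-methoxy-6-(prop-2-en-1-yl)cyclohex-2-en-1-one, via Michael adduct aldehyde 8 (not isolated), via allylated keto aldehyde 9 (not isolated)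
Conditions: DBU (5 mol %), THF, 0 °C; AcOH (5 mol %), then Pd(PPh3)4 (5 mol %), 23 °C; then pyrrolidine (30 mol %), AcOH (30 mol %), 40 °C
Reagents that add atoms: none
Why: Catalytic DBU forms the stabilised enolate of 7, whose fully substituted α-carbon adds to the unhindered CH2 terminus of 2 (Michael addition, C5–C6 bond) to give 8; Pd(PPh3)4 then ionises the allyl ester, CO2 is lost and the regiodefined ketone enolate is allylated at carbon (Tsuji decarboxylative allylation) to give 9; pyrrolidinium acetate finally condenses the methyl ketone with the aldehyde (Mannich-type aldol condensation, E1cB loss of the amine) to close C2=C3. The closest known reaction types are the Robinson-type Michael/aldol [3+3] annulation of β-keto esters with enals and the decarboxylative allylation of α,α-disubstituted allyl β-keto esters, here run in one flask. The single ring closure is a 6-(enolendo)-exo-trig attack of the methyl ketone enol on the aldehyde-derived iminium ion. The quaternary centre C6 is set in the allylation: the C–H bond of the neighbouring (S)-methine should eclipse the enolate C=C to avoid allylic 1,3-strain, and the allyl group should enter anti to the aroyl group, which corresponds to (6R). The methoxy-bearing centre C4 is set last and dynamically: the α-methoxy aldehyde epimers of 9 interconvert through the enamine, and closure should prefer the chair with the branched aroylethyl group and OMe both equatorial (allyl axial), that is OMe cis to the side chain, so both epimers funnel to (4R). The step needs C-allylation before ring closure and closure by the methyl ketone onto the aldehyde; the first is secured by quenching the base and withholding the aldol catalyst until CO2 evolution ends, the second because only this aldol can dehydrate and the electron-rich aryl ketone is a poor electrophile.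

**Compound list**
1 | methoxyacetaldehyde | COCC=O | starting material
2 | 2-methoxyprop-2-enal (2-methoxyacrolein) | C=C(OC)C=O | intermediate
3 | 1,2-dimethoxybenzene (veratrole) | COc1ccccc1OC | starting material
4 | (S)-2-chloropropanoyl chloride | C[C@H](Cl)C(Cl)=O | starting material
5 | (S)-2-chloro-1-(3,4-dimethoxyphenyl)propan-1-one | C[C@H](Cl)C(=O)c1ccc(OC)c(OC)c1 | intermediate
6 | prop-2-en-1-yl 3-oxobutanoate (allyl acetoacetate) | CC(=O)CC(=O)OCC=C | starting material
7 | prop-2-en-1-yl (2RS,3S)-2-acetyl-4-(3,4-dimethoxyphenyl)-3-methyl-4-oxobutanoate | CC(=O)C(C(=O)OCC=C)[C@H](C)C(=O)c1ccc(OC)c(OC)c1 | intermediate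
8 | prop-2-en-1-yl (3S)-2-acetyl-4-(3,4-dimethoxyphenyl)-2-(2-methoxy-3-oxopropyl)-3-methyl-4-oxobutanoate (mixture at the quaternary and methoxy-bearing carbons) | CC(=O)C(CC(OC)C=O)(C(=O)OCC=C)[C@H](C)C(=O)c1ccc(OC)c(OC)c1 | intermediate
9 | (4R,5S)-4-acetyl-6-(3,4-dimethoxyphenyl)-2-methoxy-5-methyl-6-oxo-4-(prop-2-en-1-yl)hexanal (both C2 epimers) | C=CC[C@](C(C)=O)([C@H](C)C(=O)c1ccc(OC)c(OC)c1)CC(OC)C=O | intermediate
10 | (4R,6R)-6-[(2S)-1-(3,4-dimethoxyphenyl)-1-oxopropan-2-yl]-4-methoxy-6-(prop-2-en-1-yl)cyclohex-2-en-1-one | C=CC[C@]1([C@H](C)C(=O)c2ccc(OC)c(OC)c2)C[C@@H](OC)C=CC1=O | target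

**Step count.** Total: 4 steps. Longest linear sequence: 3 steps (steps 2, 3, 4).

**Steps most likely to fail**

Step 4. The Michael addition at the congested carbon may revert before the allyl group is transferred. The allylation of the open-chain enolate may discriminate its two faces poorly, and the chair preference that sets C4 may be weak. Fallback, setting out from 7 and 2: the DBU-catalysed Michael addition is followed at once by pyrrolidinium acetate, without palladium, so that adduct 8 is trapped irreversibly by aldol condensation as prop-2-en-1-yl 1-[(2S)-1-(3,4-dimethoxyphenyl)-1-oxopropan-2-yl]-5-methoxy-2-oxocyclohex-3-ene-1-carboxylate F1. Pd2(dba)3 and the (S)-t-BuPHOX ligand in toluene then effect the decarboxylative allylation on the cyclic dienolate. There the ring methoxy group and the ligand add to the bias of the side chain. The price is that the methoxy-bearing centre is fixed before C6, so its epimers may have to be separated. The route is rejoined at 10.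

Step 3. The chlorine-bearing carbon may lose its configuration by enolisation or by exchange with liberated chloride, and elimination or O-alkylation may compete. Fallback, setting out from 6: Knoevenagel condensation with acetaldehyde (piperidine, AcOH) should give prop-2-en-1-yl 2-ethylidene-3-oxobutanoate F2. An enantioselective Stetter reaction of commercial 3,4-dimethoxybenzaldehyde with F2 (chiral aminoindanol-derived triazolium carbene precatalyst, N,N-diisopropylethylamine) then forms the aroyl–CH(CH3) bond and the stereocentre directly, with no substitution at a stereogenic carbon. The route is rejoined at 7.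

Step 2. The Lewis acid may cleave an aryl methyl ether or enolise, and so partly racemise, the aluminium-bound α-chloro ketone. Fallback, setting out from 4: amidation with N,O-dimethylhydroxylamine hydrochloride and pyridine should give (S)-2-chloro-N-methoxy-N-methylpropanamide F3. Addition of commercial 3,4-dimethoxyphenylmagnesium bromide (THF, −40 °C) to this Weinreb amide delivers the ketone without any Lewis acid and rejoins the route at 5.

**Further compounds**
F1 | step 4 | prop-2-en-1-yl 1-[(2S)-1-(3,4-dimethoxyphenyl)-1-oxopropan-2-yl]-5-methoxy-2-oxocyclohex-3-ene-1-carboxylate | C=CCOC(=O)C1(CC(OC)C=CC1=O)[C@H](C)C(=O)c2ccc(OC)c(OC)c2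
F2 | step 3 | prop-2-en-1-yl 2-ethylidene-3-oxobutanoate | CC=C(C(C)=O)C(=O)OCC=C
F3 | step 2 | (S)-2-chloro-N-methoxy-N-methylpropanamide | C[C@H](Cl)C(=O)N(C)OC
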